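(The earlier runs and the new flask were computed for substances that don't exist; noise was put on by code.)

The constants of this flask are hidden, so you read what you can of them from the autumn run, which is the same flask followed as far as 120 min.

- autumn: free monomer 0.80 M; initiator 12 mM; the very flask that is asked about, followed so far
- flask: free monomer 0.80 M; initiator 12 mM; time 15 h

- autumn (time / min: monomer in chains / %, free monomer / %): 25.0: 13.6, 86.1; 50.0: 27.2, 72.8; 80.0: 32.3, 66.9; 120: 34.5, 64.7

(readings scatter by 0.5 percentage points)

- what may be going on: monomer in chains + living end -> free monomer + living end; free monomer + initiator -> spent initiator A; initiator -> spent initiator B; free monomer + initiator -> living end + monomer in chains; free monomer + living end -> monomer in chains + living end; initiator + monomer in chains -> initiator + over-reaction product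

1. how much monomer in chains the flask holds at 15 h, in percent of the free monomer charged
2. how much free monomer the flask holds at 15 h, in percent of the free monomer charged

Take the main step by itself: living ends add free monomer, so c(free monomer) should keep falling towards zero. It doesn't. Between 80.0 min and 120 min it creeps from 66.9% to 64.7%.

Now add the step that gives monomer back. Each of the two chain steps needs a living end, so the number of ends cancels from their balance; if the giving back does not depend on c(monomer in chains), you get the floor concentration, the c(free monomer) at which living ends give back as fast as they add (the equilibrium monomer concentration). Above it, with the ends steady, the excess decays exponentially.

Reckon it by going round. Take the last reading as the floor: the excess then decays at 0.0434 /min, which leaves some excess at 120 min and lowers the floor to 64.3%. Put that back: the rate becomes 0.0396 /min and the floor 64.2%. That shift of 0.10 percentage points is less than the scatter, so stop. The floor reads 0.513 M.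

The excess halves every 17.5 min, far less than 15 h, so this flask should stand at its floor when asked.

Last come the side steps. Charge them with what the final readings leave unaccounted, 0.8 points, and my reckoning gives 64.2% free monomer and 35.0% monomer in chains.

The forecast says 64.1% and 35.2%, on the ground that “A stall with living ends still present points to reversible propagation reaching a ceiling”.

The flask holds 64.1% of free monomer and 35.6% of monomer in chains.

    monomer in chains + living end → free monomer + living end, rate k1*[living end] as long as [monomer in chains] is above zero (k = 2.00 /min)
    free monomer + initiator → spent initiator A (k = 0.00440 /M/min)
    initiator → spent initiator B (k = 3.10 × 10⁻⁶ /min)
    free monomer + initiator → living end + monomer in chains (k = 0.0610 /M/min)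
    free monomer + living end → monomer in chains + living end, rate k5*[living end]*[free monomer] (k = 3.90 /M/min)
    initiator + monomer in chains → initiator + over-reaction product (k = 0.0640 /M/min)

The slowest mode of this flask has a half-life of 0.345 h at 15 h, far shorter than the run. The floor read from the autumn run, over the charge, is 64.2% beside the 64.1% found, and divided by the 1.4 M charged in a neighbour flask, otherwise alike, it gives 36.6%, where that neighbour flask holds 36.6% of free monomer at 15 h.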